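All runs are simulated with constants of no real substance.

The ratio of partner to starting material is 0.487 in south and 1.50 in south-west. Partner is therefore the limiting reagent in south, while starting material is limiting in south-west.

| setting | epsilon | beta | south | south-west |
|---|---|---|---|---|
| starting material | 0.010 M | 0.026 M | 0.040 M | 0.013 M |
| partner | 0.0195 M | 0.0195 M | 0.0195 M | 0.0195 M |
| second substrate | 0.065 M | 0.065 M | 0.0650 M | 0.0650 M |
| free catalyst | 0.32 mM | 0.32 mM | 0.32 mM | 0.32 mM |
| temperature | 45 °C | 60 °C |  |  |
| remark | run made earlier | run made earlier | at 70 °C throughout | at 70 °C until 4.0 min, from then on at 50 °C |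
| time |  |  | 20 min | 20 min |

| run | time / min | target / % |
|---|---|---|
| epsilon | 2.50 | 3.0 |
| epsilon | 6.00 | 9.4 |
| epsilon | 15.0 | 21.6 |
| epsilon | 30.0 | 32.6 |
| beta | 1.33 | 3.7 |
| beta | 2.00 | 5.3 |
| beta | 3.00 | 9.3 |
| beta | 6.00 | 15.3 |
| beta | 10.0 | 20.6 |
| beta | 15.0 | 29.5 |

(readings scatter by 1 percentage point)

1. which of the two ends with the higher amount of target, in percent of the starting material charged ("neither" if they lie within 2 percentage points) (south / south-west / neither)
2. target at the end, in percent of the starting material charged, south
3. target at the end, in percent of the starting material charged, south-west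

Here is the puzzle: south stays hot throughout with 0.040 M of starting material, south-west gets 0.013 M and is cooled at 4.0 min, and yet we expect them to end close together.

Let r be the fractional rate of starting material, minus the logarithm of its unreacted fraction divided by time, a pseudo-first-order rate. The readings give 0.0162 min⁻¹ at 45 °C (epsilon) and 0.0277 min⁻¹ at 60 °C (beta). Extending that factor geometrically gives 0.0395 min⁻¹ at 70 °C and 0.0194 min⁻¹ at 50 °C, so our hot estimate is twice our cool one.

The proposed step makes r proportional to partner, so we define κ = r/[partner], which is 2.03 M⁻¹ min⁻¹ at 70 °C. The partner lifetime τ is then 1/(κ[starting material]), the time for partner to fall by a factor e at the charged rate. In south, τ is 12.3 min; in south-west at 70 °C it is 38.0 min. South thus spends 1.62 lifetimes and its rate sags, whereas south-west has spent 0.105 at the change.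

Holding free catalyst at its charge, and in south-west partner too, we reckon 34.9% for south and 37.4% for south-west. That puts south-west ahead by 2.5 percentage points, barely beyond the margin, from readings scattered by 1 point.

The forecast differs: it says neither, with 29% for south and 30% for south-west, reasoning of south that “the partner is used up quickly”.

The flasks give 32.9% for south and 32.2% for south-west: neither.

    starting material + partner + free catalyst → free catalyst + target (k = 7340 M⁻² min⁻¹, Ea = 37.0 kJ mol⁻¹)
    second substrate + partner + free catalyst → free catalyst + second product (k = 215 M⁻² min⁻¹, Ea = 55.0 kJ mol⁻¹)
    2 free catalyst → spent catalyst (k = 44.7 M⁻¹ min⁻¹, Ea = 54.0 kJ mol⁻¹)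
    (constants at 70 °C)

In south at 20.0 min, the target step gives partner a half-life of 17 min against 83 min for starting material, with 28.7% of the partner, 67.1% of the starting material and 63.6% of the free catalyst standing; our τ, divided by those last two fractions, gives a half-life of 20.0 min for that moment. The same κ gives a neighbour, south with 0.078 M of partner in place of its charge, a starting-material lifetime of 6.31 min, or 3.16 lifetimes at the charge, and that flask ends with 85.5% target and 51.6% of its partner.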